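Percent of target per equivalent of partner was the unit I reckoned in when you asked for a quick number on red and offered your hunch that target should rise in step with the partner, of which red held twice the charge of Friday's flask.

| flask | substrate | partner | temperature | remark | time |
|---|---|---|---|---|---|
| Friday's | 0.66 M | 0.75 equiv | 0 °C | run made earlier |  |
| red | 0.66 M | 1.50 equiv | 0 °C |  | 10 min |
| violet | 0.66 M | 1.50 equiv | 15 °C |  | 10 min |
| green | 0.66 M | 1.50 equiv | −15 °C |  | 10 min |

- Friday's (time / min: target / %, substrate / %): 0.250: 0.6, 85.4; 0.417: 3.1, 77.7; 0.667: 7.5, 68.4; 1.00: 11.2, 56.1; 2.00: 26.8, 38.4; 3.00: 33.4, 25.3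

(readings scatter by 1 percentage point)

- what was read earlier has a scatter of 1 percentage point, one standard deviation
- the earlier runs do not show what temperature does; that part of a forecast is a guess

- the flask with the highest amount of target, in percent of the substrate charged ("all alike" if they lie within 1.5 percentage points) (red / violet / green / all alike)
- final target, as a percentage of the substrate charged, in red
- final target, as a percentage of the substrate charged, in violet
- final target, as a percentage of the substrate charged, in green

Friday's flask, with [substrate] at 0.66 M and the bath at 0 °C, read 33.4 % of target on 0.75 equiv of partner at 3.00 min. That came to 44.5 % per equivalent, and I froze this partner yield, the target standing per equivalent of partner charged, knowing it was a reading with a scatter of 1 percentage point. It was also a moving figure, since target had climbed from 26.8 % at 2.00 min, and nothing in Friday's flask showed that it would hold at a larger charge, so I took your hunch as a knowing bet. Frozen and multiplied by the 1.50 equiv of red, it gave 66.8 %. Friday's flask said nothing about temperature, so I reckoned no number for violet or green.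

The forecast stood lower than my reckoning for red: it named red as the best flask and gave 55 % (28 % to 85 %) for red, 47 % (15 % to 80 %) for violet and 42 % (22 % to 68 %) for green, expecting that “target should then level off or erode”.

Red gave 64.7 %, against 58.6 % in violet and 41.2 % in green, so red held the most, as the forecast had said, though 9.7 points above its figure. In red at 10.0 min the partner stood at 0 % of its charge. The partner yield of red came to 43.1 % per equivalent, against the 44.5 % I had frozen, and my 66.8 % stood 2.1 points above the flask.

    partner → second intermediate (k = 0.106 s⁻¹, Ea = 72.0 kJ mol⁻¹)
    substrate ⇌ open intermediate (K = 2.60, k = 0.0107 s⁻¹, Ea = 66.0 kJ mol⁻¹, ΔH = −52.0 kJ mol⁻¹)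
    open intermediate + second intermediate → target (k = 0.0264 M⁻¹ s⁻¹, Ea = 49.0 kJ mol⁻¹)
    2 second intermediate → homo product (k = 0.00705 M⁻¹ s⁻¹, Ea = 57.0 kJ mol⁻¹)
    (constants at 0 °C)

Violet run with 0.380 equiv of partner gets 16.9 % from the frozen yield. The computed flask gave 27.8 %, which is 73.2 % per equivalent, higher than the frozen figure, so the reckoning fell 11 points short.

Readings and results are simulated for an exercise, noise included.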